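Look for the slowness of this flask in the tail of its curve, not at its start.

electrophile 0.50 mM; nucleophile 0.450 mM; free base 0.400 mM; scavenger 0.250 mM (fed, over 0.25 s); time 50 s

    electrophile + nucleophile → acid set free + product (k1 = 1630 /M/s)
    nucleophile + acid set free ⇌ protonated nucleophile, settled at all times (K2 = 61800 /M)
    acid set free + free base ⇌ salt of the base, settled at all times (K3 = 1.9 × 10⁸ /M)
    acid set free → by-product carried off (k4 = 2.14 /s)
    acid set free + free base ⇌ idle adduct, settled at all times (K5 = 19000 /M)
    acid set free + scavenger → scavenged by-product (k6 = 3520 /M/s)

- acid set free is meant together with its idle adduct
- run time (flask): 50 s

- part of the electrophile that has reacted at 50 s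
- share of the unused nucleophile that is free and not bound as protonated nucleophile, at 50 s

Draw reacted electrophile against time, beginning with the slope. At the charges the first step runs at 0.367 mM/s, so a straight line would use up the nucleophile charge in 1.23 s; but the slope falls as both reactants fall.

Next fix the level. The nucleophile is the limiting reagent, charged below the electrophile and consumed one for one, so the curve can rise to 90.0%.

Now find the concentration that sets the order of the rate. [electrophile] always exceeds [nucleophile] by 0.0500 mM. Where [nucleophile] equals this excess, [electrophile] is still 0.100 mM, twice the excess, so the rate turns pseudo-first-order in [nucleophile] later, with [nucleophile] far below the excess and [electrophile] close to it. Define the tail constant as the first step's rate constant times the excess: 0.0815 /s, a lifetime of 12.3 s. While the nucleophile stays free, the ratio [nucleophile]/[electrophile] decays with this constant from the start, before the rate is pseudo-first-order.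

Test the acid before trusting that. The free base holds acid with 76000 against the nucleophile's 28, both at starting charges, and the carrying-off step alone halves free acid in 0.32 s, far inside the tail lifetime. So count the nucleophile as free.

Place the knee where [nucleophile] equals the excess, the ratio having dropped from 0.900 to 0.500: at 7.21 s, with 80.0% reacted. By 50 s the ratio is 0.0153, which leaves 7.77 × 10⁻⁴ mM of nucleophile, so my c is 89.8%. My reckoning stops there and gives no number for fr, which needs the late [acid set free].

The forecast says 89.8% and 99.2%, holding that the “nucleophile therefore runs out almost as if uninhibited”.

The simulation of this flask gives 89.8% and 99.2%, with 0.19% of the charged nucleophile left where the tail constant gave 0.173%. Apply the constant to the neighbour flask with 0.18 mM of nucleophile: its level is 36.0%, its tail constant 0.522 /s, and it stands at 36.0%. Apply it to this flask at ten times the time: 40.7 lifetimes have passed and c reads 90.0%. This flask still moves elsewhere: by-product carried off climbs from 0.0457 mM to 0.0874 mM, and free base from 3.69% to 17.7% of its charge at 500 s.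

(The numbers of this flask were chosen freely; the flask was simulated.)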